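## Retrosynthetic overview
1. The target comes from a 14-membered 3E-en-6-yne cembranolide by Z-selective semihydrogenation (C6=C7) and reagent-controlled epoxidation (C3–C4).
2. Key step: the 14-membered carbocycle comes from a 16-membered allyl alkynoate macrolactone. Pd(0) extrudes CO2 and contracts the ring, which forms C5–C6.
3. The macrolactone comes from a seco acid (C5–O bond). Its cis-α-methylene-γ-lactone comes from α-aminoxylation (C13) and an indium Barbier coupling (C1–C14) of an aldehyde acid with an allylic bromide.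
4. The aldehyde acid (C6–C14) is built from a silyl ynone, an allyl unit, methyl but-2-ynoate and CO2. C8 is set by asymmetric allylboration and C12 by CuH reduction.
5. The bromide is built from a propargyl ether, Me3Al, oxirane and methyl propiolate. Ring order: γ-lactone, then 16-membered lactone, then 14-membered carbocycle, then oxirane.

Assumption: cembrane numbering is used (C1 = ring CH bearing C15, C14 = lactone O–CH, C13 = CHOH, C12 = CHMe, C8 = C(OH)Me, C3/C4 = oxirane); the silyl groups in commercial 1 and 13 are counted as protecting groups; and for each chiral catalyst the antipode is the one that gives the drawn configuration.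

## Route

Step 1
Reactants: 1 4-(trimethylsilyl)but-3-yn-2-one; 2 allylmagnesium bromide
Product: 4 (S)-3-methyl-1-(trimethylsilyl)hex-5-en-1-yn-3-ol, via allyldiisopropoxyborane 3 (not isolated)
Conditions: 2, B(Oi-Pr)3, Et2O, −78 °C → rt, HCl·Et2O, filter; then 1, 3,3′-Br2-BINOL (15 mol %, the enantiomer that furnishes the S alcohol), PhCF3/PhMe 3:1, −35 °C; aq work-up
Reagents that add atoms: triisopropyl borate CC(C)OB(OC(C)C)OC(C)C (its boron unit is carried only by 3)
Why: Diol-catalysed asymmetric allylboration of a ketone, in which the BINOL-bound allylboronate adds 1,2 through a closed chair transition state to the Si face of the ynone (alkynyl pseudo-equatorial, methyl pseudo-axial) and sets C8 as S.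

Step 2
Reactants: 4 (S)-3-methyl-1-(trimethylsilyl)hex-5-en-1-yn-3-ol; 5 methyl but-2-ynoate
Product: 7 methyl (2E,7S)-7-hydroxy-3,7-dimethyl-9-(trimethylsilyl)non-2-en-8-ynoate, via B-alkyl-9-BBN adduct 6 (not isolated)
Conditions: 9-BBN-H (1.2 equiv), THF, 0 °C → rt; then 5, CuOAc (5 mol %), P(OPh)3 (10 mol %), KOt-Bu (10 mol %), t-BuOH (1 equiv), dioxane, 40 °C
Reagents that add atoms: 9-borabicyclo[3.3.1]nonane B1C2CCCC1CCC2 (carried only by 6)
Why: Anti-Markovnikov hydroboration is selective for the terminal alkene (the silyl alkyne and tertiary OH react far more slowly), and Cu-catalysed conjugate addition of the alkylborane to the alkynoate (syn carbocupration, then protonation) gives only the 2E enoate.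

Step 3
Reactants: 7 methyl (2E,7S)-7-hydroxy-3,7-dimethyl-9-(trimethylsilyl)non-2-en-8-ynoate
Product: 8 methyl (3S,7S)-7-hydroxy-3,7-dimethyl-9-(trimethylsilyl)non-8-ynoate
Conditions: Cu(OAc)2·H2O (3 mol %), (R)-DTBM-SEGPHOS (3.3 mol %), (EtO)2MeSiH, t-BuOH, PhMe, 0 °C; aq NH4F
Reagents that add atoms: none
Why: In this CuH-catalysed asymmetric conjugate reduction (1,4-hydrosilylation), ligand-controlled hydride delivery to one face of the geometrically pure E-enoate sets C12 as S, and the unactivated silyl alkyne is not touched at 0 °C.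

Step 4
Reactants: 8 methyl (3S,7S)-7-hydroxy-3,7-dimethyl-9-(trimethylsilyl)non-8-ynoate
Product: 10 (3S,7S)-3,7-dimethylnon-8-yne-1,7-diol, via TMS-alkynyl diol 9 (not isolated)
Conditions: LiBH4, THF/MeOH, 0 °C → rt; then K2CO3 (cat.), MeOH, rt
Reagents that add atoms: none
Why: Borohydride reduces the ester without hydrometallating the alkyne, carbonate-catalysed methanolysis then cleaves the C(sp)–Si bond, and no stereocentre is involved.

Step 5
Reactants: 10 (3S,7S)-3,7-dimethylnon-8-yne-1,7-diol
Product: 11 (4S,8S)-4,10-dihydroxy-4,8-dimethyldec-2-ynoic acid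
Conditions: n-BuLi (3.3 equiv), THF, −78 → −20 °C; CO2 (g); 1 M HCl
Reagents that add atoms: carbon dioxide O=C=O
Why: This is carboxylation of a lithium acetylide, and the alkyl carbonates formed at the two alkoxides lose CO2 again on acidification.

Step 6
Reactants: 11 (4S,8S)-4,10-dihydroxy-4,8-dimethyldec-2-ynoic acid
Product: 12 (4S,8S)-4-hydroxy-4,8-dimethyl-10-oxodec-2-ynoic acid
Conditions: DMP (1.1 equiv), CH2Cl2, 0 °C
Reagents that add atoms: none
Why: Dess–Martin oxidation converts the only oxidisable (primary) alcohol, the tertiary carbinol and the acid are inert, and the α-carbon (C13) is still CH2 so nothing can epimerise.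

Step 7
Reactants: 13 tert-butyldimethyl(prop-2-yn-1-yloxy)silane; 14 oxirane
Product: 16 (E)-5-[(tert-butyldimethylsilyl)oxy]-4-methylpent-3-en-1-ol, via alkenyldimethylalane 15 (not isolated)
Conditions: Me3Al, Cp2ZrCl2 (25 mol %), CH2Cl2, 0 °C → rt; swap to hexane/THF, n-BuLi, −78 °C; 14, −78 → 0 °C
Reagents that add atoms: trimethylaluminium C[Al](C)C
Why: Negishi Zr-catalysed syn-carboalumination places Me on the internal carbon, and the derived alanate opens oxirane with retention, which fixes the 3E trisubstituted alkene.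

Step 8
Reactants: 16 (E)-5-[(tert-butyldimethylsilyl)oxy]-4-methylpent-3-en-1-ol
Product: 17 (E)-5-[(tert-butyldimethylsilyl)oxy]-4-methylpent-3-enal
Conditions: DMP, NaHCO3, CH2Cl2, 0 °C (used crude)
Reagents that add atoms: none
Why: Buffered Dess–Martin oxidation is neutral enough to give the β,γ-unsaturated aldehyde without the alkene moving into conjugation.

Step 9
Reactants: 17 (E)-5-[(tert-butyldimethylsilyl)oxy]-4-methylpent-3-enal; 18 methyl propiolate
Product: 20 methyl (5E)-7-[(tert-butyldimethylsilyl)oxy]-3-hydroxy-6-methyl-2-methylidenehept-5-enoate (racemic at C3), via alpha-aluminoacrylate 19 (not isolated)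
Conditions: 18, i-Bu2AlH, NMO, THF, 0 °C; then 17, 0 °C → rt
Reagents that add atoms: diisobutylaluminium hydride CC(C)C[AlH]CC(C)C (its aluminium unit is carried only by 19)
Why: Vinylalumination is a fast, amine-free surrogate of the Morita–Baylis–Hillman reaction, so the base-sensitive aldehyde does not isomerise, and the new carbinol centre is racemic but is erased in step 10.

Step 10
Reactants: 20 methyl (5E)-7-[(tert-butyldimethylsilyl)oxy]-3-hydroxy-6-methyl-2-methylidenehept-5-enoate
Product: 21 methyl (2Z,5E)-2-(bromomethyl)-7-[(tert-butyldimethylsilyl)oxy]-6-methylhepta-2,5-dienoate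
Conditions: NBS, Me2S, CH2Cl2, 0 °C → rt
Reagents that add atoms: N-bromosuccinimide O=C1CCC(=O)N1Br
Why: SN2′ bromination of a Baylis–Hillman alcohol through its alkoxysulfonium salt gives the thermodynamically preferred Z bromide (C2 cis to CH2Br), and the silyl ether survives.

Step 11
Reactants: 12 (4S,8S)-4-hydroxy-4,8-dimethyl-10-oxodec-2-ynoic acid; 21 methyl (2Z,5E)-2-(bromomethyl)-7-[(tert-butyldimethylsilyl)oxy]-6-methylhepta-2,5-dienoate
Product: 24 (4S,8S,9R,10R,11S,13E)-15-[(tert-butyldimethylsilyl)oxy]-4,10-dihydroxy-11-(3-methoxy-3-oxoprop-1-en-2-yl)-4,8,14-trimethyl-9-[(phenylamino)oxy]pentadec-13-en-2-ynoic acid, via alpha-aminoxy aldehyde 22 (not isolated), via allylindium dibromide 23 (not isolated)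
Conditions: 12, PhNO (1.0 equiv), L-proline (30 mol %), DMSO, rt, 30 min; then 21 (1.3 equiv), In powder, THF/H2O, rt
Reagents that add atoms: nitrosobenzene O=Nc1ccccc1
Why: In this tandem organocatalytic α-aminoxylation and aqueous indium Barbier allylation, L-proline enamine catalysis sets C13 as R, the In(III) chelate of the aldehyde and C13 oxygens directs attack to give the 13,14-syn diol pattern (C14 R), and the Z-allylindium reacts at its γ-carbon through a chair to give the 1,14-syn adduct (C1 S) needed for the cis-lactone.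

Step 12
Reactants: 24 Barbier adduct (name as in step 11)
Product: 26 (4S,8S,9R)-4,9-dihydroxy-9-{(2R,3S)-3-[(2E)-4-hydroxy-3-methylbut-2-en-1-yl]-4-methylidene-5-oxooxolan-2-yl}-4,8-dimethylnon-2-ynoic acid, via triol methyl ester 25 (not isolated)
Conditions: CuSO4·5H2O (30 mol %), MeOH, 0 °C → rt; then 48 % aq HF, MeCN, 0 °C → rt
Reagents that add atoms: none
Why: Cu(II)-catalysed N–O cleavage frees the C13 hydroxyl without a reducing metal, and aqueous HF then removes the primary TBS ether and catalyses lactonisation of the C14 hydroxyl onto the methyl ester (the five-membered ring is favoured over the six-membered ring through O13) without touching any stereocentre.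

Step 13
Reactants: 26 seco acid (name as in step 12)
Product: 27 16-membered ynoate macrolactone (1S,3E,8S,12S,13R,14R), i.e. compound 28 with a C(=O)O unit inserted between C6 and C5 and cis-fused to the α-methylene-γ-lactone
Conditions: PPh3, DIAD, PhMe/THF, 0 °C, slow addition of 26 (final 1 mM)
Reagents that add atoms: none
Why: Mitsunobu macrolactonisation activates only the primary allylic C5–OH, the acidic ynoic acid (pKa about 2.6) is an ideal partner, and closure through O13 would need a strained 10-membered cycloalkyne while O8 is tertiary.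

Step 14
Reactants: 27 16-membered ynoate macrolactone
Product: 28 (1S,3E,8S,12S,13R,14R)-8,13-dihydroxycembra-3,15(17)-dien-6-yn-16,14-olide
Conditions: Pd(PPh3)4 (10 mol %), PhMe (1 mM), 75 °C
Reagents that add atoms: none
Why: Proposed new method: CO2-extrusive ring contraction of a macrocyclic allyl alkynoate. Pd(0) ionises the allylic C5–O bond to a π-allyl-Pd alkynoate whose two ends stay on the same metal, loss of CO2 gives a (π-allyl)(alkynyl)Pd metallacycle, and C(sp3)–C(sp) reductive elimination at the unhindered terminus C5 closes the 14-membered carbocycle. Attack at C3 would give a strained 12-membered ring, the syn-π-allyl keeps the 3E geometry, irreversible CO2 loss drives the contraction, and high dilution suppresses crossover. The closest known reaction type is the Pd-catalysed decarboxylative sp–sp3 coupling of acyclic allyl alkynoates (Tsuji–Trost ionisation, decarboxylation, reductive elimination), which has not been shown on a macrolactone or as a ring contraction.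

Step 15
Reactants: 28 (1S,3E,8S,12S,13R,14R)-8,13-dihydroxycembra-3,15(17)-dien-6-yn-16,14-olide
Product: 29 (1S,3R,4R,8S,12S,13R,14R)-3,4-epoxy-8,13-dihydroxycembr-15(17)-en-6-yn-16,14-olide
Conditions: D-fructose-derived Shi ketone (30 mol %), Oxone, K2CO3, Bu4NHSO4, MeCN/DMM, aq Na2B4O7–EDTA buffer, 0 °C
Reagents that add atoms: potassium peroxymonosulfate (Oxone) [K+].[O-]S(=O)(=O)OO
Why: Shi asymmetric epoxidation is used because the C3=C4 bond is the only electron-rich alkene (the exocyclic enoate and the alkyne are inert to the dioxirane), and the D-fructose-derived dioxirane gives the R,R oxirane from an E-trisubstituted alkene through the spiro transition state under reagent control.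

Step 16
Reactants: 29 (1S,3R,4R,8S,12S,13R,14R)-3,4-epoxy-8,13-dihydroxycembr-15(17)-en-6-yn-16,14-olide
Product: 30 (1S,3R,4R,6Z,8S,12S,13R,14R)-3,4-epoxy-8,13-dihydroxycembra-6,15(17)-dien-16,14-olide (CNP0304380.1)
Conditions: H2 (1 atm), Lindlar Pd (Pd/CaCO3–Pb), quinoline, EtOAc, 0 °C, stopped at 1.0 equiv H2
Reagents that add atoms: none
Why: Lindlar semihydrogenation adds H2 syn to the more strongly adsorbed alkyne and gives the 6Z alkene, and the poisoned catalyst with a stoichiometric H2 cut-off spares the oxirane and the α-methylene lactone.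

## Compound list
1 | 4-(trimethylsilyl)but-3-yn-2-one | CC(=O)C#C[Si](C)(C)C | starting material
2 | allylmagnesium bromide | C=CC[Mg]Br | starting material
3 | allyldiisopropoxyborane | C=CCB(OC(C)C)OC(C)C | intermediate
4 | (S)-3-methyl-1-(trimethylsilyl)hex-5-en-1-yn-3-ol | C=CC[C@](C)(O)C#C[Si](C)(C)C | intermediate
5 | methyl but-2-ynoate | CC#CC(=O)OC | starting material
6 | B-[(4S)-4-hydroxy-4-methyl-6-(trimethylsilyl)hex-5-yn-1-yl]-9-BBN | B1(CCC[C@](C)(O)C#C[Si](C)(C)C)C2CCCC1CCC2 | intermediate
7 | methyl (2E,7S)-7-hydroxy-3,7-dimethyl-9-(trimethylsilyl)non-2-en-8-ynoate | COC(=O)/C=C(\C)CCC[C@](C)(O)C#C[Si](C)(C)C | intermediate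
8 | methyl (3S,7S)-7-hydroxy-3,7-dimethyl-9-(trimethylsilyl)non-8-ynoate | COC(=O)C[C@@H](C)CCC[C@](C)(O)C#C[Si](C)(C)C | intermediate
9 | (3S,7S)-3,7-dimethyl-9-(trimethylsilyl)non-8-yne-1,7-diol | OCC[C@@H](C)CCC[C@](C)(O)C#C[Si](C)(C)C | intermediate
10 | (3S,7S)-3,7-dimethylnon-8-yne-1,7-diol | OCC[C@@H](C)CCC[C@](C)(O)C#C | intermediate
11 | (4S,8S)-4,10-dihydroxy-4,8-dimethyldec-2-ynoic acid | OCC[C@@H](C)CCC[C@](C)(O)C#CC(=O)O | intermediate
12 | (4S,8S)-4-hydroxy-4,8-dimethyl-10-oxodec-2-ynoic acid | O=CC[C@@H](C)CCC[C@](C)(O)C#CC(=O)O | intermediate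
13 | tert-butyldimethyl(prop-2-yn-1-yloxy)silane | C#CCO[Si](C)(C)C(C)(C)C | starting material
14 | oxirane | C1CO1 | starting material
15 | (E)-[3-(tert-butyldimethylsilyloxy)-2-methylprop-1-en-1-yl]dimethylalane | C[Al](C)/C=C(\C)CO[Si](C)(C)C(C)(C)C | intermediate
16 | (E)-5-[(tert-butyldimethylsilyl)oxy]-4-methylpent-3-en-1-ol | OCC/C=C(\C)CO[Si](C)(C)C(C)(C)C | intermediate
17 | (E)-5-[(tert-butyldimethylsilyl)oxy]-4-methylpent-3-enal | O=CC/C=C(\C)CO[Si](C)(C)C(C)(C)C | intermediate
18 | methyl propiolate | C#CC(=O)OC | starting material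
19 | [1-(methoxycarbonyl)vinyl]diisobutylalane | C=C(C(=O)OC)[Al](CC(C)C)CC(C)C | intermediate
20 | methyl (5E)-7-[(tert-butyldimethylsilyl)oxy]-3-hydroxy-6-methyl-2-methylidenehept-5-enoate (racemic) | C=C(C(=O)OC)C(O)C/C=C(\C)CO[Si](C)(C)C(C)(C)C | intermediate
21 | methyl (2Z,5E)-2-(bromomethyl)-7-[(tert-butyldimethylsilyl)oxy]-6-methylhepta-2,5-dienoate | COC(=O)/C(CBr)=C/C/C=C(\C)CO[Si](C)(C)C(C)(C)C | intermediate
22 | (4S,8S,9R)-4-hydroxy-4,8-dimethyl-10-oxo-9-[(phenylamino)oxy]dec-2-ynoic acid | O=C[C@H](ONc1ccccc1)[C@@H](C)CCC[C@](C)(O)C#CC(=O)O | intermediate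
23 | allylindium dibromide derived from 21 | COC(=O)/C(C[In](Br)Br)=C/C/C=C(\C)CO[Si](C)(C)C(C)(C)C | intermediate
24 | (4S,8S,9R,10R,11S,13E)-15-[(tert-butyldimethylsilyl)oxy]-4,10-dihydroxy-11-(3-methoxy-3-oxoprop-1-en-2-yl)-4,8,14-trimethyl-9-[(phenylamino)oxy]pentadec-13-en-2-ynoic acid | C=C(C(=O)OC)[C@H](C/C=C(\C)CO[Si](C)(C)C(C)(C)C)[C@@H](O)[C@H](ONc1ccccc1)[C@@H](C)CCC[C@](C)(O)C#CC(=O)O | intermediate
25 | (4S,8S,9R,10R,11S,13E)-15-[(tert-butyldimethylsilyl)oxy]-4,9,10-trihydroxy-11-(3-methoxy-3-oxoprop-1-en-2-yl)-4,8,14-trimethylpentadec-13-en-2-ynoic acid | C=C(C(=O)OC)[C@H](C/C=C(\C)CO[Si](C)(C)C(C)(C)C)[C@@H](O)[C@H](O)[C@@H](C)CCC[C@](C)(O)C#CC(=O)O | intermediate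
26 | (4S,8S,9R)-4,9-dihydroxy-9-{(2R,3S)-3-[(2E)-4-hydroxy-3-methylbut-2-en-1-yl]-4-methylidene-5-oxooxolan-2-yl}-4,8-dimethylnon-2-ynoic acid | C=C1C(=O)O[C@@H]([C@H](O)[C@@H](C)CCC[C@](C)(O)C#CC(=O)O)[C@H]1C/C=C(\C)CO | intermediate
27 | 16-membered ynoate macrolactone (1S,3E,8S,12S,13R,14R), C(=O)O inserted between C6 and C5 of 28 | C=C1C(=O)O[C@H]2[C@H](O)[C@@H](C)CCC[C@](C)(O)C#CC(=O)OC/C(C)=C/C[C@@H]12 | intermediate
28 | (1S,3E,8S,12S,13R,14R)-8,13-dihydroxycembra-3,15(17)-dien-6-yn-16,14-olide | C=C1C(=O)O[C@H]2[C@H](O)[C@@H](C)CCC[C@](C)(O)C#CC/C(C)=C/C[C@@H]12 | intermediate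
29 | (1S,3R,4R,8S,12S,13R,14R)-3,4-epoxy-8,13-dihydroxycembr-15(17)-en-6-yn-16,14-olide | C=C1C(=O)O[C@H]2[C@H](O)[C@@H](C)CCC[C@](C)(O)C#CC[C@@]3(C)O[C@@H]3C[C@@H]12 | intermediate
30 | (1S,3R,4R,6Z,8S,12S,13R,14R)-3,4-epoxy-8,13-dihydroxycembra-6,15(17)-dien-16,14-olide (CNP0304380.1) | C=C1C(=O)O[C@H]2[C@H](O)[C@@H](C)CCC[C@](C)(O)/C=C\C[C@@]3(C)O[C@@H]3C[C@@H]12 | target

## Step count and risks
Total step count: 16. Longest linear sequence: 12 (steps 1–6 and 11–16).

**Step 14 (the proposed new step).**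
- Failure modes: β-hydride elimination or protonation of the π-allyl/alkynyl pair, oligomerisation, and 3E/3Z scrambling.
- The fallback sets out from 26 and comes back to the route at 28, using only known reactions.
- Cu(I)-catalysed protodecarboxylation of the ynoic acid (CuCl, Et3N, MeCN, 60 °C) gives (4S,5R)-5-[(1R,2S,6S)-1,6-dihydroxy-2,6-dimethyloct-7-yn-1-yl]-4-[(2E)-4-hydroxy-3-methylbut-2-en-1-yl]-3-methylideneoxolan-2-one F2.
- Corey–Kim chlorination (NCS, Me2S, CH2Cl2, −20 °C) converts only the primary allylic alcohol and gives (4S,5R)-4-[(2E)-4-chloro-3-methylbut-2-en-1-yl]-5-[(1R,2S,6S)-1,6-dihydroxy-2,6-dimethyloct-7-yn-1-yl]-3-methylideneoxolan-2-one F3.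
- Intramolecular Cu(I)-mediated coupling of the alkyne with the allyl chloride (CuI, NaI, Cs2CO3, DMF, 1 mM, syringe pump) then closes the 14-membered ring directly to 28.

**Step 11.**
- Failure modes: only modest 13,14-syn selectivity from the aminoxy chelate, lability of 22, and alkylation of proline by 21.
- The fallback sets out from 12 and comes back at 25. It uncouples the tandem and changes the control element to a free hydroxyl.
- After the aminoxylation of 12, the N–O bond of 22 is cleaved first (CuSO4, MeOH) to give (4S,8S,9R)-4,9-dihydroxy-4,8-dimethyl-10-oxodec-2-ynoic acid F1, which is handled as its hydrate in water.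
- The Barbier reaction with 21 and indium is then run in water/THF. The known chelation of indium by a free α-hydroxyl gives the syn,syn triad and delivers 25 directly.

**Step 16.**
- Failure mode: competing reduction or isomerisation of the α-methylene lactone.
- The fallback sets out from 29 and comes back at 30. It replaces hydrogenation by an alkyne-specific addition.
- Pt-catalysed syn-hydrosilylation (Karstedt catalyst, (EtO)3SiH, THF, rt) places silicon on the less hindered C6 and gives (6E)-6-(triethoxysilyl)-3,4-epoxy-8,13-dihydroxycembra-6,15(17)-dien-16,14-olide F4.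
- Stereoretentive protodesilylation (AgF, THF/MeOH/H2O, rt, dark) then gives the 6Z alkene 30.

## Further compounds
F1 | step 11 | (4S,8S,9R)-4,9-dihydroxy-4,8-dimethyl-10-oxodec-2-ynoic acid | O=C[C@H](O)[C@@H](C)CCC[C@](C)(O)C#CC(=O)O
F2 | step 14 | (4S,5R)-5-[(1R,2S,6S)-1,6-dihydroxy-2,6-dimethyloct-7-yn-1-yl]-4-[(2E)-4-hydroxy-3-methylbut-2-en-1-yl]-3-methylideneoxolan-2-one | C=C1C(=O)O[C@@H]([C@H](O)[C@@H](C)CCC[C@](C)(O)C#C)[C@H]1C/C=C(\C)CO
F3 | step 14 | (4S,5R)-4-[(2E)-4-chloro-3-methylbut-2-en-1-yl]-5-[(1R,2S,6S)-1,6-dihydroxy-2,6-dimethyloct-7-yn-1-yl]-3-methylideneoxolan-2-one | C=C1C(=O)O[C@@H]([C@H](O)[C@@H](C)CCC[C@](C)(O)C#C)[C@H]1C/C=C(\C)CCl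
F4 | step 16 | (6E)-6-(triethoxysilyl)-3,4-epoxy-8,13-dihydroxycembra-6,15(17)-dien-16,14-olide | C=C1C(=O)O[C@H]2[C@H](O)[C@@H](C)CCC[C@](C)(O)/C=C(/[Si](OCC)(OCC)OCC)\C[C@@]3(C)O[C@@H]3C[C@@H]12
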